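The α-methylene-γ-butyrolactone (ring O–C12–C11–C7–C6) is disconnected at O–C6 and C11–C12, so that the O–C12(=O) unit is one molecule of CO2. The precursor is an acyclic 2-bromoalkene (C11–Br) with an allylic chloride of inverted configuration at C6, next to the C4=C5 alkene. In one flask, bromine–lithium exchange, capture of CO2 at C11 and 5-exo displacement of chloride by the new carboxylate close the lactone and set C6 by inversion. The step exploits the allylic C6 and its γ-relationship to C11. Ring-closing metathesis at C1=C10 then forms the ten-membered ring, and a hydroxyl-directed asymmetric epoxidation installs the oxirane.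

Key step: step 13

Remark: atom labels C1–C15 follow germacranolide numbering (ring C1–C10, C11–C13 on C7, C14 on C10, C15 on C4); in acyclic intermediates they mean the carbons that become these atoms.
Remark: CIP descriptors at C7 change between some intermediates only because substituent priorities change; the ring-cis C1=C10 bond is E by CIP because C14 carries oxygen.
Remark: compounds 1, 6, 8 and 15 are taken as commercially available.

Step 1
Reactants: 1 2-bromoprop-2-en-1-ol
Product: 2 [(2-bromoprop-2-en-1-yl)oxy](tert-butyl)dimethylsilane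
Conditions: TBSCl, imidazole, DMF, 0 °C to rt
Reagents that add atoms: tert-butyldimethylsilyl chloride (CC(C)(C)[Si](C)(C)Cl)
Why: Standard O-silylation of the primary allylic alcohol (imidazole-promoted silyl ether formation) should mask the future C14 hydroxyl for the organometallic steps.

Step 2
Reactants: 2 [(2-bromoprop-2-en-1-yl)oxy](tert-butyl)dimethylsilane
Product: 4 3-{[(tert-butyldimethylsilyl)oxy]methyl}but-3-en-1-ol, via vinyllithium 3 (not isolated)
Conditions: t-BuLi (2 equiv), Et2O, −78 °C; then oxirane, BF3·OEt2, −78 °C; H2O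
Reagents that add atoms: oxirane (C1CO1)
Why: Bromine–lithium exchange should give the 2-lithioallyl ether, whose BF3-assisted SN2 opening of oxirane (epoxide opening by an organolithium) adds C8 and C9; −78 °C suppresses β-elimination of the silyloxy group.

Step 3
Reactants: 4 3-{[(tert-butyldimethylsilyl)oxy]methyl}but-3-en-1-ol
Product: 5 3-{[(tert-butyldimethylsilyl)oxy]methyl}but-3-enal
Conditions: Dess–Martin periodinane, NaHCO3, CH2Cl2, 0 °C; used at once
Reagents that add atoms: none
Why: Dess–Martin oxidation under buffered, non-basic conditions should give the β,γ-unsaturated aldehyde without migration of the 1,1-disubstituted alkene into conjugation.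

Step 4
Reactants: 6 3-bromobut-3-en-1-ol
Product: 7 3-bromobut-3-enoic acid
Conditions: TEMPO (cat.), PhI(OAc)2, MeCN/H2O, rt
Reagents that add atoms: water (O)
Why: Nitroxyl-catalysed oxidation with a hypervalent iodine co-oxidant should take the primary alcohol through the aldehyde hydrate to the acid and leave the vinyl bromide untouched.

Step 5
Reactants: 7 3-bromobut-3-enoic acid; 8 (4R)-4-benzyl-1,3-oxazolidin-2-one
Product: 10 (4R)-4-benzyl-3-(3-bromobut-3-enoyl)-1,3-oxazolidin-2-one, via mixed anhydride 9 (not isolated)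
Conditions: PivCl, Et3N, THF, −20 °C; then 8, LiCl, −20 °C to rt
Reagents that add atoms: none
Why: N-Acylation of the oxazolidinone through the mixed pivalic anhydride should give the imide without strong base, which limits migration of the β,γ-alkene.

Step 6
Reactants: 10 (4R)-4-benzyl-3-(3-bromobut-3-enoyl)-1,3-oxazolidin-2-one; 5 3-{[(tert-butyldimethylsilyl)oxy]methyl}but-3-enal
Product: 12 (4R)-4-benzyl-3-[(2R,3S)-2-(1-bromoethenyl)-5-{[(tert-butyldimethylsilyl)oxy]methyl}-3-hydroxyhex-5-enoyl]-1,3-oxazolidin-2-one, via boron enolate 11 (not isolated)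
Conditions: Bu2BOTf, i-Pr2NEt, CH2Cl2, −78 to 0 °C; then 5, −78 to 0 °C; pH 7 buffer, MeOH, H2O2
Reagents that add atoms: none
Why: Evans syn-aldol reaction: the Z-dibutylboron enolate should react through a closed chair (Zimmerman–Traxler) transition state on the face opposite the benzyl group, which sets C7 (2R) and C8 (3S) together.

Step 7
Reactants: 12 (4R)-4-benzyl-3-[(2R,3S)-2-(1-bromoethenyl)-5-{[(tert-butyldimethylsilyl)oxy]methyl}-3-hydroxyhex-5-enoyl]-1,3-oxazolidin-2-one
Product: 13 (2R,3S)-2-(1-bromoethenyl)-5-{[(tert-butyldimethylsilyl)oxy]methyl}-3-hydroxy-N-methoxy-N-methylhex-5-enamide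
Conditions: MeNH(OMe)·HCl, AlMe3, CH2Cl2, −20 to 0 °C
Reagents that add atoms: N,O-dimethylhydroxylamine hydrochloride (CNOC.Cl)
Why: Aluminium-amide transamination (Weinreb amide formation), helped by the free β-hydroxyl, should release the auxiliary and give an acyl donor that stops at the ketone stage.

Step 8
Reactants: 13 (2R,3S)-2-(1-bromoethenyl)-5-{[(tert-butyldimethylsilyl)oxy]methyl}-3-hydroxy-N-methoxy-N-methylhex-5-enamide
Product: 14 (2R,3S)-2-(1-bromoethenyl)-5-{[(tert-butyldimethylsilyl)oxy]methyl}-N-methoxy-N-methyl-3-[(triethylsilyl)oxy]hex-5-enamide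
Conditions: TESOTf, 2,6-lutidine, CH2Cl2, −78 to 0 °C
Reagents that add atoms: triethylsilyl trifluoromethanesulfonate (CC[Si](CC)(CC)OS(=O)(=O)C(F)(F)F)
Why: Silylation with the silyl triflate and a hindered pyridine base should protect C8–OH as a triethylsilyl ether that can later be removed beside the primary tert-butyldimethylsilyl ether.

Step 9
Reactants: 15 hex-1-en-5-yne
Product: 17 (1E)-1-iodo-2-methylhexa-1,5-diene, via alkenylalane 16 (not isolated)
Conditions: AlMe3, Cp2ZrCl2 (cat.), CH2Cl2, 0 °C to rt; then I2, THF, −30 °C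
Reagents that add atoms: trimethylaluminium (C[Al](C)C); iodine (II)
Why: Zirconium-catalysed carboalumination (Negishi) should add methyl and aluminium syn and regioselectively across the alkyne only, and iodinolysis with retention should give the E-iodide that fixes the C4=C5 geometry.

Step 10
Reactants: 17 (1E)-1-iodo-2-methylhexa-1,5-diene; 14 (2R,3S)-2-(1-bromoethenyl)-5-{[(tert-butyldimethylsilyl)oxy]methyl}-N-methoxy-N-methyl-3-[(triethylsilyl)oxy]hex-5-enamide
Product: 19 (5E,8R,9S)-8-(1-bromoethenyl)-11-{[(tert-butyldimethylsilyl)oxy]methyl}-5-methyl-9-[(triethylsilyl)oxy]dodeca-1,5,11-trien-7-one, via alkenyllithium 18 (not isolated)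
Conditions: 17, t-BuLi (2 equiv), Et2O, −78 °C; then 14, THF, −78 °C; H2O
Reagents that add atoms: none
Why: Acyl substitution of the Weinreb amide by the alkenyllithium (ketone synthesis through a stable chelated tetrahedral intermediate) should give the E-enone, and the low temperature limits deprotonation at C7.

Step 11
Reactants: 19 (5E,8R,9S)-8-(1-bromoethenyl)-11-{[(tert-butyldimethylsilyl)oxy]methyl}-5-methyl-9-[(triethylsilyl)oxy]dodeca-1,5,11-trien-7-one
Product: 20 (5E,7R,8S,9S)-8-(1-bromoethenyl)-11-{[(tert-butyldimethylsilyl)oxy]methyl}-5-methyl-9-[(triethylsilyl)oxy]dodeca-1,5,11-trien-7-ol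
Conditions: (R)-2-methyl-CBS-oxazaborolidine (0.5 equiv), catecholborane, toluene, −78 °C; aqueous work-up
Reagents that add atoms: none
Why: Corey–Bakshi–Shibata reduction: the oxazaborolidine should direct hydride from catecholborane to one carbonyl face (alkenyl as the large group), which sets the C6 carbinol (7R in chain numbering), and catecholborane leaves the alkenes alone.

Step 12
Reactants: 20 (5E,7R,8S,9S)-8-(1-bromoethenyl)-11-{[(tert-butyldimethylsilyl)oxy]methyl}-5-methyl-9-[(triethylsilyl)oxy]dodeca-1,5,11-trien-7-ol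
Product: 21 (5E,7S,8R,9S)-8-(1-bromoethenyl)-11-{[(tert-butyldimethylsilyl)oxy]methyl}-7-chloro-5-methyl-9-[(triethylsilyl)oxy]dodeca-1,5,11-triene
Conditions: PPh3, hexachloroacetone, CH2Cl2, −20 to 0 °C
Reagents that add atoms: hexachloroacetone (O=C(C(Cl)(Cl)Cl)C(Cl)(Cl)Cl)
Why: Appel-type chlorination should pass through the alkoxyphosphonium salt and SN2 attack of chloride, so that C6 is inverted to the (7S)-chloride; this reagent pair is chosen because it converts allylic alcohols with little allylic shift.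

Step 13
Reactants: 21 (5E,7S,8R,9S)-8-(1-bromoethenyl)-11-{[(tert-butyldimethylsilyl)oxy]methyl}-7-chloro-5-methyl-9-[(triethylsilyl)oxy]dodeca-1,5,11-triene
Product: 24 (4S,5R)-4-[(1S)-3-{[(tert-butyldimethylsilyl)oxy]methyl}-1-[(triethylsilyl)oxy]but-3-en-1-yl]-3-methylidene-5-[(1E)-2-methylhexa-1,5-dien-1-yl]oxolan-2-one, via alkenyllithium 22 (not isolated), via lithium carboxylate 23 (not isolated)
Conditions: t-BuLi (2.1 equiv), THF/Et2O/pentane, −100 °C, 5 min; CO2 (1 atm), −100 to −40 °C; then DMPU, 45 °C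
Reagents that add atoms: carbon dioxide (O=C=O)
Why: t-BuLi should exchange the vinylic bromide faster than it attacks the secondary allylic chloride at −100 °C, alkenyllithium 22 adds to CO2 to give carboxylate 23, and on warming with DMPU the carboxylate oxygen displaces chloride at C6. The closest known reaction types are the carboxylation of alkenyllithiums with CO2 and lactonization by intramolecular O-alkylation of a carboxylate with an allylic halide. The lactone ring (O, C12, C11, C7, C6) closes in the 5-exo-tet mode. C6 is set by SN2 inversion of the (7S)-chloride, so its configuration is relayed from the reagent-controlled reduction of step 11, while C7 and C8 are not touched. The step needs SN2 over SN2′ closure and carboxylation before any attack of C11–Li on C6–Cl; the seven-membered ring that closure at C4 would require, the very low exchange temperature and the immediate CO2 quench should secure both.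

Step 14
Reactants: 24 (4S,5R)-4-[(1S)-3-{[(tert-butyldimethylsilyl)oxy]methyl}-1-[(triethylsilyl)oxy]but-3-en-1-yl]-3-methylidene-5-[(1E)-2-methylhexa-1,5-dien-1-yl]oxolan-2-one
Product: 25 (3aS,4S,6E,10E,11aR)-6-{[(tert-butyldimethylsilyl)oxy]methyl}-10-methyl-3-methylidene-4-[(triethylsilyl)oxy]-3a,4,5,8,9,11a-hexahydrocyclodeca[b]furan-2(3H)-one
Conditions: second-generation Grubbs catalyst RuCl2(=CHPh)(PCy3)(H2IMes) (10 mol %), toluene (1 mM), 80 °C, argon sparge
Reagents that add atoms: none
Why: Ring-closing olefin metathesis between the monosubstituted C1 alkene and the 1,1-disubstituted C10 alkene should close the ten-membered ring with the ring-cis C1=C10 geometry favoured in a medium ring; the electron-poor exocyclic methylene and the trisubstituted C4=C5 alkene should stay out.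

Step 15
Reactants: 25 (3aS,4S,6E,10E,11aR)-6-{[(tert-butyldimethylsilyl)oxy]methyl}-10-methyl-3-methylidene-4-[(triethylsilyl)oxy]-3a,4,5,8,9,11a-hexahydrocyclodeca[b]furan-2(3H)-one
Product: 26 (3aR,4S,6E,10E,11aR)-6-{[(tert-butyldimethylsilyl)oxy]methyl}-4-hydroxy-10-methyl-3-methylidene-3a,4,5,8,9,11a-hexahydrocyclodeca[b]furan-2(3H)-one
Conditions: PPTS (cat.), MeOH, 0 °C to rt
Reagents that add atoms: none
Why: Acid-catalysed methanolysis should cleave the secondary triethylsilyl ether much faster than the primary tert-butyldimethylsilyl ether (selective desilylation).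

Step 16
Reactants: 26 (3aR,4S,6E,10E,11aR)-6-{[(tert-butyldimethylsilyl)oxy]methyl}-4-hydroxy-10-methyl-3-methylidene-3a,4,5,8,9,11a-hexahydrocyclodeca[b]furan-2(3H)-one
Product: 27 (3aR,4S,6E,10E,11aR)-6-{[(tert-butyldimethylsilyl)oxy]methyl}-10-methyl-3-methylidene-2-oxo-2,3,3a,4,5,8,9,11a-octahydrocyclodeca[b]furan-4-yl 2-methylprop-2-enoate
Conditions: methacrylic anhydride, Et3N, DMAP (cat.), CH2Cl2, 0 °C to rt
Reagents that add atoms: methacrylic anhydride (C=C(C)C(=O)OC(=O)C(C)=C)
Why: DMAP-catalysed acylation of the secondary C8 alcohol with the anhydride should give the methacrylate with retention at C8.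

Step 17
Reactants: 27 (3aR,4S,6E,10E,11aR)-6-{[(tert-butyldimethylsilyl)oxy]methyl}-10-methyl-3-methylidene-2-oxo-2,3,3a,4,5,8,9,11a-octahydrocyclodeca[b]furan-4-yl 2-methylprop-2-enoate
Product: 28 (3aR,4S,6E,10E,11aR)-6-(hydroxymethyl)-10-methyl-3-methylidene-2-oxo-2,3,3a,4,5,8,9,11a-octahydrocyclodeca[b]furan-4-yl 2-methylprop-2-enoate
Conditions: HF·pyridine, pyridine, THF, 0 °C
Reagents that add atoms: none
Why: Fluoride-mediated desilylation with buffered HF·pyridine should free the C14 allylic alcohol without touching the esters or the Michael acceptors.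

Step 18
Reactants: 28 (3aR,4S,6E,10E,11aR)-6-(hydroxymethyl)-10-methyl-3-methylidene-2-oxo-2,3,3a,4,5,8,9,11a-octahydrocyclodeca[b]furan-4-yl 2-methylprop-2-enoate
Product: 29 (1R,6R,7R,8S,10R)-1,10-epoxy-14-hydroxy-8-(methacryloyloxy)germacra-4E,11(13)-dien-6,12-olide
Conditions: Ti(Oi-Pr)4, D-(−)-diethyl tartrate, t-BuOOH, 4 Å molecular sieves, CH2Cl2, −20 °C
Reagents that add atoms: tert-butyl hydroperoxide (CC(C)(C)OO)
Why: Katsuki–Sharpless asymmetric epoxidation: the titanium–tartrate complex binds the C14 allylic alcohol, so only C1=C10 is epoxidized, and D-(−)-diethyl tartrate should deliver oxygen to the face that gives the (1R,10R)-oxirane.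

Step 19
Reactants: 29 (1R,6R,7R,8S,10R)-1,10-epoxy-14-hydroxy-8-(methacryloyloxy)germacra-4E,11(13)-dien-6,12-olide
Product: 30 (1R,6R,7R,8S,10R)-14-acetoxy-1,10-epoxy-8-(methacryloyloxy)germacra-4E,11(13)-dien-6,12-olide
Conditions: Ac2O, pyridine, DMAP (cat.), CH2Cl2, 0 °C
Reagents that add atoms: acetic anhydride (CC(=O)OC(C)=O)
Why: Acetylation of the primary epoxy alcohol (nucleophilic acyl transfer catalysis) should give the target without opening the epoxide.

Compound list
1 | 2-bromoprop-2-en-1-ol | C=C(Br)CO | starting material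
2 | [(2-bromoprop-2-en-1-yl)oxy](tert-butyl)dimethylsilane | C=C(Br)CO[Si](C)(C)C(C)(C)C | intermediate
3 | {3-[(tert-butyldimethylsilyl)oxy]prop-1-en-2-yl}lithium | [Li]C(=C)CO[Si](C)(C)C(C)(C)C | intermediate
4 | 3-{[(tert-butyldimethylsilyl)oxy]methyl}but-3-en-1-ol | OCCC(=C)CO[Si](C)(C)C(C)(C)C | intermediate
5 | 3-{[(tert-butyldimethylsilyl)oxy]methyl}but-3-enal | O=CCC(=C)CO[Si](C)(C)C(C)(C)C | intermediate
6 | 3-bromobut-3-en-1-ol | C=C(Br)CCO | starting material
7 | 3-bromobut-3-enoic acid | C=C(Br)CC(=O)O | intermediate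
8 | (4R)-4-benzyl-1,3-oxazolidin-2-one | O=C1N[C@H](Cc2ccccc2)CO1 | starting material
9 | 3-bromobut-3-enoic 2,2-dimethylpropanoic anhydride | C=C(Br)CC(=O)OC(=O)C(C)(C)C | intermediate
10 | (4R)-4-benzyl-3-(3-bromobut-3-enoyl)-1,3-oxazolidin-2-one | C=C(Br)CC(=O)N1[C@H](Cc2ccccc2)COC1=O | intermediate
11 | (Z)-O-dibutylboryl enolate of 10 | C=C(Br)/C=C(\OB(CCCC)CCCC)N1[C@H](Cc2ccccc2)COC1=O | intermediate
12 | (4R)-4-benzyl-3-[(2R,3S)-2-(1-bromoethenyl)-5-{[(tert-butyldimethylsilyl)oxy]methyl}-3-hydroxyhex-5-enoyl]-1,3-oxazolidin-2-one | C=C(Br)[C@@H](C(=O)N1[C@H](Cc2ccccc2)COC1=O)[C@@H](O)CC(=C)CO[Si](C)(C)C(C)(C)C | intermediate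
13 | (2R,3S)-2-(1-bromoethenyl)-5-{[(tert-butyldimethylsilyl)oxy]methyl}-3-hydroxy-N-methoxy-N-methylhex-5-enamide | C=C(Br)[C@@H](C(=O)N(C)OC)[C@@H](O)CC(=C)CO[Si](C)(C)C(C)(C)C | intermediate
14 | (2R,3S)-2-(1-bromoethenyl)-5-{[(tert-butyldimethylsilyl)oxy]methyl}-N-methoxy-N-methyl-3-[(triethylsilyl)oxy]hex-5-enamide | C=C(Br)[C@@H](C(=O)N(C)OC)[C@@H](O[Si](CC)(CC)CC)CC(=C)CO[Si](C)(C)C(C)(C)C | intermediate
15 | hex-1-en-5-yne | C#CCCC=C | starting material
16 | dimethyl[(1E)-2-methylhexa-1,5-dien-1-yl]alumane | C[Al](C)/C=C(\C)CCC=C | intermediate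
17 | (1E)-1-iodo-2-methylhexa-1,5-diene | I/C=C(\C)CCC=C | intermediate
18 | [(1E)-2-methylhexa-1,5-dien-1-yl]lithium | [Li]/C=C(\C)CCC=C | intermediate
19 | (5E,8R,9S)-8-(1-bromoethenyl)-11-{[(tert-butyldimethylsilyl)oxy]methyl}-5-methyl-9-[(triethylsilyl)oxy]dodeca-1,5,11-trien-7-one | C=C(Br)[C@@H](C(=O)/C=C(\C)CCC=C)[C@@H](O[Si](CC)(CC)CC)CC(=C)CO[Si](C)(C)C(C)(C)C | intermediate
20 | (5E,7R,8S,9S)-8-(1-bromoethenyl)-11-{[(tert-butyldimethylsilyl)oxy]methyl}-5-methyl-9-[(triethylsilyl)oxy]dodeca-1,5,11-trien-7-ol | C=C(Br)[C@@H]([C@H](O)/C=C(\C)CCC=C)[C@@H](O[Si](CC)(CC)CC)CC(=C)CO[Si](C)(C)C(C)(C)C | intermediate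
21 | (5E,7S,8R,9S)-8-(1-bromoethenyl)-11-{[(tert-butyldimethylsilyl)oxy]methyl}-7-chloro-5-methyl-9-[(triethylsilyl)oxy]dodeca-1,5,11-triene | C=C(Br)[C@@H]([C@@H](Cl)/C=C(\C)CCC=C)[C@@H](O[Si](CC)(CC)CC)CC(=C)CO[Si](C)(C)C(C)(C)C | intermediate
22 | alkenyllithium from 21 (lithium in place of bromine at C11) | [Li]C(=C)[C@@H]([C@@H](Cl)/C=C(\C)CCC=C)[C@@H](O[Si](CC)(CC)CC)CC(=C)CO[Si](C)(C)C(C)(C)C | intermediate
23 | lithium carboxylate from 22 (CO2Li at C11, chloride still at C6) | [Li+].[O-]C(=O)C(=C)[C@@H]([C@@H](Cl)/C=C(\C)CCC=C)[C@@H](O[Si](CC)(CC)CC)CC(=C)CO[Si](C)(C)C(C)(C)C | intermediate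
24 | (4S,5R)-4-[(1S)-3-{[(tert-butyldimethylsilyl)oxy]methyl}-1-[(triethylsilyl)oxy]but-3-en-1-yl]-3-methylidene-5-[(1E)-2-methylhexa-1,5-dien-1-yl]oxolan-2-one | C=C1C(=O)O[C@H](/C=C(\C)CCC=C)[C@H]1[C@@H](O[Si](CC)(CC)CC)CC(=C)CO[Si](C)(C)C(C)(C)C | intermediate
25 | (3aS,4S,6E,10E,11aR)-6-{[(tert-butyldimethylsilyl)oxy]methyl}-10-methyl-3-methylidene-4-[(triethylsilyl)oxy]-3a,4,5,8,9,11a-hexahydrocyclodeca[b]furan-2(3H)-one | CC[Si](CC)(CC)O[C@H]1C/C(CO[Si](C)(C)C(C)(C)C)=C\CC/C(C)=C/[C@H]2OC(=O)C(=C)[C@H]12 | intermediate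
26 | (3aR,4S,6E,10E,11aR)-6-{[(tert-butyldimethylsilyl)oxy]methyl}-4-hydroxy-10-methyl-3-methylidene-3a,4,5,8,9,11a-hexahydrocyclodeca[b]furan-2(3H)-one | O[C@H]1C/C(CO[Si](C)(C)C(C)(C)C)=C\CC/C(C)=C/[C@H]2OC(=O)C(=C)[C@H]12 | intermediate
27 | (3aR,4S,6E,10E,11aR)-6-{[(tert-butyldimethylsilyl)oxy]methyl}-10-methyl-3-methylidene-2-oxo-2,3,3a,4,5,8,9,11a-octahydrocyclodeca[b]furan-4-yl 2-methylprop-2-enoate | C=C(C)C(=O)O[C@H]1C/C(CO[Si](C)(C)C(C)(C)C)=C\CC/C(C)=C/[C@H]2OC(=O)C(=C)[C@H]12 | intermediate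
28 | (3aR,4S,6E,10E,11aR)-6-(hydroxymethyl)-10-methyl-3-methylidene-2-oxo-2,3,3a,4,5,8,9,11a-octahydrocyclodeca[b]furan-4-yl 2-methylprop-2-enoate | C=C(C)C(=O)O[C@H]1C/C(CO)=C\CC/C(C)=C/[C@H]2OC(=O)C(=C)[C@H]12 | intermediate
29 | (1R,6R,7R,8S,10R)-1,10-epoxy-14-hydroxy-8-(methacryloyloxy)germacra-4E,11(13)-dien-6,12-olide | C=C(C)C(=O)O[C@H]1C[C@]2(CO)O[C@@H]2CC/C(C)=C/[C@H]2OC(=O)C(=C)[C@H]12 | intermediate
30 | (1R,6R,7R,8S,10R)-14-acetoxy-1,10-epoxy-8-(methacryloyloxy)germacra-4E,11(13)-dien-6,12-olide | C=C(C)C(=O)O[C@H]1C[C@]2(COC(C)=O)O[C@@H]2CC/C(C)=C/[C@H]2OC(=O)C(=C)[C@H]12 | target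

Total step count: 19 steps. Longest linear sequence: 16 steps (from 1 through steps 1–3, 6–8 and 10–19).

Steps most likely to fail

Step 13. The alkenyllithium or t-BuLi may attack the allylic chloride (cyclization or elimination) before CO2 is captured, or the chloride may ionize so that C6 loses its configuration. The fallback keeps CO2 as the source of O and C12 but separates the organolithium stage from the electrophile. It sets out from enone 19. Reduction with the enantiomeric (S)-2-methyl-CBS-oxazaborolidine and catecholborane should give the C6-epimeric alcohol F1. Treatment with t-BuLi (3 equiv) at −78 °C, CO2 and a cold, mildly acidic work-up should give the hydroxy acid F2, which is used at once. Mitsunobu lactonization (PPh3, DIAD, THF, 0 °C) should then let the carboxylate oxygen displace the activated C6 oxygen with inversion, and the route is rejoined at lactone 24.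

Step 14. Ring closure may be outrun by intermolecular metathesis, a ruthenium carbene loaded on C10 may close a six-membered ring onto C5, or the ring-trans isomer may form. The fallback closes the carbocycle before the lactone is present. It sets out from alcohol 20. Ring-closing metathesis with the same catalyst should give the ten-membered bromo alcohol F3, and PPh3/hexachloroacetone should give the inverted carbocyclic chloride F4. The conditions of step 13 (t-BuLi, CO2, then warming with DMPU) should then give the lactone on the preformed ring, and the route is rejoined at 25.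

Step 12. The alkoxyphosphonium intermediate may ionize to the 1,1-dialkyl-substituted allyl cation, which would erode the C6 configuration or shift chlorine to C4. The fallback avoids any inversion at C6 and replaces steps 12 and 13. It sets out from bromo alcohol 20. Carbonylative lactonization with Pd(PPh3)4 (zerovalent palladium), CO (1 atm) and Et3N in MeCN at 60 °C should convert the vinyl bromide and the retained C6 hydroxyl directly into the lactone. The route is rejoined at 24, and no further compound is made (entry F0).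

Further compounds
F1 | step 13 | (5E,7S,8S,9S)-8-(1-bromoethenyl)-11-{[(tert-butyldimethylsilyl)oxy]methyl}-5-methyl-9-[(triethylsilyl)oxy]dodeca-1,5,11-trien-7-ol | C=C(Br)[C@@H]([C@@H](O)/C=C(\C)CCC=C)[C@@H](O[Si](CC)(CC)CC)CC(=C)CO[Si](C)(C)C(C)(C)C
F2 | step 13 | (3S,4S,5E)-3-[(1S)-3-{[(tert-butyldimethylsilyl)oxy]methyl}-1-[(triethylsilyl)oxy]but-3-en-1-yl]-4-hydroxy-6-methyl-2-methylidenedeca-5,9-dienoic acid | OC(=O)C(=C)[C@@H]([C@@H](O)/C=C(\C)CCC=C)[C@@H](O[Si](CC)(CC)CC)CC(=C)CO[Si](C)(C)C(C)(C)C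
F3 | step 14 | (1R,2E,6E,9S,10S)-10-(1-bromoethenyl)-7-{[(tert-butyldimethylsilyl)oxy]methyl}-3-methyl-9-[(triethylsilyl)oxy]cyclodeca-2,6-dien-1-ol | C=C(Br)[C@H]1[C@H](O)/C=C(\C)CC/C=C(CO[Si](C)(C)C(C)(C)C)\C[C@@H]1O[Si](CC)(CC)CC
F4 | step 14 | tert-butyl{[(1E,5E,7S,8R,9S)-8-(1-bromoethenyl)-7-chloro-5-methyl-9-[(triethylsilyl)oxy]cyclodeca-1,5-dien-1-yl]methoxy}dimethylsilane | C=C(Br)[C@H]1[C@@H](Cl)/C=C(\C)CC/C=C(CO[Si](C)(C)C(C)(C)C)\C[C@@H]1O[Si](CC)(CC)CC
F0 | step 12 | none | none
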